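A direct plan would set the benzyl-bearing carbon by alkylating a chiral 3-arylpropanoyl oxazolidinone with a bromoacetate,
reduce and lactonise to the 4-(arylmethyl)butyrolactone A1, add 3,4-dimethoxybenzaldehyde to its enolate to give aldol A2,
then open the lactone and turn both CH2O carbons into methyl groups via dimesylate A3 and hydride, acetylate and free the phenol.
Its weak points would be: (a) the lactone-enolate aldol, since the carbinol configuration would rest on a modest kinetic
preference and an epimer would have to be separated; (b) the run of about eight steps (protection, auxiliary on and off,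
lactonisation) that would deliver only A1 with one stereocentre; (c) lactone reduction, double mesylation and double hydride
displacement, with a silyl ether put on and taken off around them: five late steps that would add no complexity and in which
a mono-mesylate could close a tetrahydrofuran on precious material.

Chain locants: C1 (CHOAc on ring A, 3,4-dimethoxyphenyl), C2 and C3 (CH–CH3), C4 (CH2 on ring B, 4-hydroxy-3-methoxyphenyl).
Cuts, in retrosynthetic order: C3–H (hydroxyl-directed hydrogenation of C3=CH2); C3=CH2 and C3–C4 (methylenation; benzyl Grignard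
on a Weinreb amide); C1–H together with C2–H (ketoreductase reduction under dynamic kinetic resolution); C2–CH3 (methylation).
Enabling feature: C2 lies between C1, which carries ring A, and C3; with C1 as ketone and C3 as ester carbonyl the C2–H is
acidic, so C2 racemises while the enzyme reduces one enantiomer. No ring is formed; rings A and B come with the starting materials.
No aldol sets a stereocentre, both methyl carbons enter without deoxygenation, and one phenol silyl ether is the only protecting group.

Key step: step 2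

Assumption: a ketoreductase with syn-(2R,3R) preference for 2 can be chosen from a commercial enzyme panel, as is usual for 2-methyl-3-oxo-3-arylpropanoates.

Step 1
Reactants: 1 ethyl 3-(3,4-dimethoxyphenyl)-3-oxopropanoate
Product: 2 ethyl (2RS)-3-(3,4-dimethoxyphenyl)-2-methyl-3-oxopropanoate
Conditions: MeI (1.05 equiv), K2CO3 (1.5 equiv), acetone, rt
Reagents that add atoms: iodomethane, CI
Why: C-alkylation of the 1,3-dicarbonyl enolate with one equivalent of iodomethane should give the mono-methyl keto ester, whose configuration at C2 is labile and therefore need not be controlled.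

Step 2
Reactants: 2 ethyl (2RS)-3-(3,4-dimethoxyphenyl)-2-methyl-3-oxopropanoate
Product: 3 ethyl (2R,3R)-3-(3,4-dimethoxyphenyl)-3-hydroxy-2-methylpropanoate
Conditions: ketoreductase (NADPH-dependent, syn-(2R,3R)-selective), NADP+ (cat.), iPrOH (15 vol%), DMSO (5 vol%), K2HPO4/KH2PO4 buffer (0.1 M, pH 7.5), 30 °C
Reagents that add atoms: none
Why: The ketoreductase transfers the hydride of NADPH (regenerated from propan-2-ol, which ends as acetone) to one face of the aryl ketone of only one enantiomer of 2, while the unreactive enantiomer racemises through the enol because the C2–H lies between the ketone and the ester carbonyl; this dynamic kinetic resolution can convert all of the racemate. The closest known reaction type is the ketoreductase reduction of racemic 2-alkyl-3-oxo esters such as ethyl 2-methyl-3-oxo-3-phenylpropanoate, for which enzymes of syn and of anti preference are available. No ring is closed. The carbinol centre (3R in 3, C1 of the target) is controlled by the face of hydride delivery fixed in the active site, and the methyl-bearing centre (2R in 3, C2 of the target) by the enzyme's choice between the two interconverting enantiomers. The step needs the syn-(2R,3R) isomer out of four and racemisation faster than reduction: the first is secured by the choice of enzyme, the second by the 1,3-dicarbonyl acidity of C2–H at pH 7.5 and by the slow hydride acceptance of the electron-rich 3,4-dimethoxyphenyl ketone.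

Step 3
Reactants: 3 ethyl (2R,3R)-3-(3,4-dimethoxyphenyl)-3-hydroxy-2-methylpropanoate
Product: 4 (2R,3R)-3-(3,4-dimethoxyphenyl)-3-hydroxy-N-methoxy-N,2-dimethylpropanamide
Conditions: MeNH(OMe)·HCl (3 equiv), iPrMgCl (6.5 equiv), THF, −20 to 0 °C
Reagents that add atoms: N,O-dimethylhydroxylamine hydrochloride, CNOC.Cl
Why: Weinreb amide formation by aminolysis of the ester with the magnesium amide runs on the magnesium alkoxide of the free hydroxy ester at low temperature, where neither retro-aldol cleavage nor epimerisation at C2 is expected.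

Step 4
Reactants: 5 vanillin (4-hydroxy-3-methoxybenzaldehyde)
Product: 6 4-{[tert-butyl(dimethyl)silyl]oxy}-3-methoxybenzaldehyde
Conditions: TBSCl (1.2 equiv), imidazole (2.5 equiv), DMF, rt
Reagents that add atoms: tert-butyldimethylsilyl chloride, CC(C)(C)[Si](C)(C)Cl
Why: Imidazole-mediated silylation masks the acidic phenol for the Grignard step as an aryl silyl ether that fluoride removes at the end without touching an ester.

Step 5
Reactants: 6 4-{[tert-butyl(dimethyl)silyl]oxy}-3-methoxybenzaldehyde
Product: 7 (4-{[tert-butyl(dimethyl)silyl]oxy}-3-methoxyphenyl)methanol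
Conditions: NaBH4 (1 equiv), THF/EtOH, 0 °C
Reagents that add atoms: none
Why: Borohydride reduction of the aldehyde is fast at 0 °C, where the aryl silyl ether should survive.

Step 6
Reactants: 7 (4-{[tert-butyl(dimethyl)silyl]oxy}-3-methoxyphenyl)methanol
Product: 8 tert-butyl[4-(chloromethyl)-2-methoxyphenoxy]dimethylsilane
Conditions: PPh3 (1.3 equiv), N-chlorosuccinimide (1.3 equiv), CH2Cl2, 0 °C to rt
Reagents that add atoms: N-chlorosuccinimide, O=C1CCC(=O)N1Cl
Why: Appel-type chlorination through the alkoxyphosphonium ion converts the benzylic alcohol into the chloride under neutral conditions that spare the aryl silyl ether.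

Step 7
Reactants: 4 (2R,3R)-3-(3,4-dimethoxyphenyl)-3-hydroxy-N-methoxy-N,2-dimethylpropanamide; 8 tert-butyl[4-(chloromethyl)-2-methoxyphenoxy]dimethylsilane
Product: 10 (3R,4R)-1-(4-{[tert-butyl(dimethyl)silyl]oxy}-3-methoxyphenyl)-4-(3,4-dimethoxyphenyl)-4-hydroxy-3-methylbutan-2-one, via benzylic Grignard reagent 9 (not isolated)
Conditions: 8 (3.5 equiv), Mg turnings (4 equiv), 2-MeTHF, 0 to 10 °C; then 4, THF, −20 to 0 °C; sat. aq NH4Cl
Reagents that add atoms: none
Why: In this Grignard addition to a Weinreb amide the first equivalent deprotonates the hydroxyl and the second gives a chelated tetrahedral intermediate that collapses to the ketone only on work-up, so over-addition and retro-aldol cleavage are avoided, while 2-MeTHF limits Wurtz coupling of the benzylic chloride.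

Step 8
Reactants: 10 (3R,4R)-1-(4-{[tert-butyl(dimethyl)silyl]oxy}-3-methoxyphenyl)-4-(3,4-dimethoxyphenyl)-4-hydroxy-3-methylbutan-2-one
Product: 11 (1R,2S)-3-[(4-{[tert-butyl(dimethyl)silyl]oxy}-3-methoxyphenyl)methyl]-1-(3,4-dimethoxyphenyl)-2-methylbut-3-en-1-ol
Conditions: Tebbe reagent Cp2Ti(μ-Cl)(μ-CH2)AlMe2 (3 equiv, toluene), pyridine (0.5 equiv), THF, −40 to 0 °C; sat. aq NaHCO3, Celite
Reagents that add atoms: Tebbe reagent, Cp2Ti(μ-Cl)(μ-CH2)AlMe2, C[Al](C)C[Ti](Cl)(C1C=CC=C1)C1C=CC=C1
Why: Tebbe methylenation with the titanium methylidene is not basic toward the α-C–H bonds of the benzyl ketone, so the carbonyl should be converted into C3=CH2 without epimerisation of the neighbouring centre or retro-aldol cleavage, the free hydroxyl only consuming extra reagent (the descriptor of the methyl-bearing centre changes from R to S only through the priority rules).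

Step 9
Reactants: 11 (1R,2S)-3-[(4-{[tert-butyl(dimethyl)silyl]oxy}-3-methoxyphenyl)methyl]-1-(3,4-dimethoxyphenyl)-2-methylbut-3-en-1-ol
Product: 12 (1R,2S,3R)-4-(4-{[tert-butyl(dimethyl)silyl]oxy}-3-methoxyphenyl)-1-(3,4-dimethoxyphenyl)-2,3-dimethylbutan-1-ol
Conditions: [Rh(nbd)(dppb)]BF4 (5 mol%), H2 (50 bar), CH2Cl2, rt
Reagents that add atoms: none
Why: In this hydroxyl-directed hydrogenation the C1 hydroxyl binds the cationic rhodium and delivers H2 to the alkene face on which the carbinol carbon lies, and the chelate with the C2 methyl turned toward the =CH2 terminus and the C2–H toward the arylmethyl group (least A1,2 strain) should be favoured, which places the new C3 methyl syn to the C2 methyl (3R); the high H2 pressure is meant to outrun double-bond migration.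

Step 10
Reactants: 12 (1R,2S,3R)-4-(4-{[tert-butyl(dimethyl)silyl]oxy}-3-methoxyphenyl)-1-(3,4-dimethoxyphenyl)-2,3-dimethylbutan-1-ol
Product: 13 (1R,2S,3R)-4-(4-{[tert-butyl(dimethyl)silyl]oxy}-3-methoxyphenyl)-1-(3,4-dimethoxyphenyl)-2,3-dimethylbutyl acetate
Conditions: Ac2O (3 equiv), pyridine (5 equiv), DMAP (0.1 equiv), CH2Cl2, 0 °C to rt
Reagents that add atoms: acetic anhydride, CC(=O)OC(C)=O
Why: DMAP-catalysed O-acylation of the secondary benzylic alcohol leaves the C1–O bond intact, so 1R is retained.

Step 11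
Reactants: 13 (1R,2S,3R)-4-(4-{[tert-butyl(dimethyl)silyl]oxy}-3-methoxyphenyl)-1-(3,4-dimethoxyphenyl)-2,3-dimethylbutyl acetate
Product: 14 (1R,2S,3R)-1-(3,4-dimethoxyphenyl)-4-(4-hydroxy-3-methoxyphenyl)-2,3-dimethylbutyl acetate
Conditions: TBAF (1.1 equiv), AcOH (1.5 equiv), THF, 0 °C
Reagents that add atoms: none
Why: Fluoride cleaves the aryl O–Si bond within minutes, and the acetic acid buffer keeps the phenoxide concentration low so that the benzylic acetate should be neither hydrolysed nor transferred.

Compound list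
1 | ethyl 3-(3,4-dimethoxyphenyl)-3-oxopropanoate | CCOC(=O)CC(=O)c1ccc(OC)c(OC)c1 | starting material
2 | ethyl (2RS)-3-(3,4-dimethoxyphenyl)-2-methyl-3-oxopropanoate | CCOC(=O)C(C)C(=O)c1ccc(OC)c(OC)c1 | intermediate
3 | ethyl (2R,3R)-3-(3,4-dimethoxyphenyl)-3-hydroxy-2-methylpropanoate | CCOC(=O)[C@H](C)[C@@H](O)c1ccc(OC)c(OC)c1 | intermediate
4 | (2R,3R)-3-(3,4-dimethoxyphenyl)-3-hydroxy-N-methoxy-N,2-dimethylpropanamide | CON(C)C(=O)[C@H](C)[C@@H](O)c1ccc(OC)c(OC)c1 | intermediate
5 | vanillin (4-hydroxy-3-methoxybenzaldehyde) | COc1cc(C=O)ccc1O | starting material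
6 | 4-{[tert-butyl(dimethyl)silyl]oxy}-3-methoxybenzaldehyde | COc1cc(C=O)ccc1O[Si](C)(C)C(C)(C)C | intermediate
7 | (4-{[tert-butyl(dimethyl)silyl]oxy}-3-methoxyphenyl)methanol | COc1cc(CO)ccc1O[Si](C)(C)C(C)(C)C | intermediate
8 | tert-butyl[4-(chloromethyl)-2-methoxyphenoxy]dimethylsilane | COc1cc(CCl)ccc1O[Si](C)(C)C(C)(C)C | intermediate
9 | [(4-{[tert-butyl(dimethyl)silyl]oxy}-3-methoxyphenyl)methyl]magnesium chloride | COc1cc(C[Mg]Cl)ccc1O[Si](C)(C)C(C)(C)C | intermediate
10 | (3R,4R)-1-(4-{[tert-butyl(dimethyl)silyl]oxy}-3-methoxyphenyl)-4-(3,4-dimethoxyphenyl)-4-hydroxy-3-methylbutan-2-one | COc1cc(CC(=O)[C@H](C)[C@@H](O)c2ccc(OC)c(OC)c2)ccc1O[Si](C)(C)C(C)(C)C | intermediate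
11 | (1R,2S)-3-[(4-{[tert-butyl(dimethyl)silyl]oxy}-3-methoxyphenyl)methyl]-1-(3,4-dimethoxyphenyl)-2-methylbut-3-en-1-ol | COc1cc(CC(=C)[C@H](C)[C@@H](O)c2ccc(OC)c(OC)c2)ccc1O[Si](C)(C)C(C)(C)C | intermediate
12 | (1R,2S,3R)-4-(4-{[tert-butyl(dimethyl)silyl]oxy}-3-methoxyphenyl)-1-(3,4-dimethoxyphenyl)-2,3-dimethylbutan-1-ol | COc1cc(C[C@@H](C)[C@H](C)[C@@H](O)c2ccc(OC)c(OC)c2)ccc1O[Si](C)(C)C(C)(C)C | intermediate
13 | (1R,2S,3R)-4-(4-{[tert-butyl(dimethyl)silyl]oxy}-3-methoxyphenyl)-1-(3,4-dimethoxyphenyl)-2,3-dimethylbutyl acetate | COc1cc(C[C@@H](C)[C@H](C)[C@@H](OC(C)=O)c2ccc(OC)c(OC)c2)ccc1O[Si](C)(C)C(C)(C)C | intermediate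
14 | (1R,2S,3R)-1-(3,4-dimethoxyphenyl)-4-(4-hydroxy-3-methoxyphenyl)-2,3-dimethylbutyl acetate | COc1cc(C[C@@H](C)[C@H](C)[C@@H](OC(C)=O)c2ccc(OC)c(OC)c2)ccc1O | target

Total step count: 11. Longest linear sequence: 8 steps (steps 1, 2, 3, 7, 8, 9, 10, 11 from 1; the branch from vanillin, steps 4 to 11, is equally long).

Steps most likely to fail:

Step 2. No enzyme of the panel might accept the 3,4-dimethoxyphenyl ketone with syn-(2R,3R) preference, or racemisation at C2 might lag behind reduction so that only a kinetic resolution takes place. The fallback moves the reduction to the amide and to a ruthenium catalyst. It sets out from 2, which would be converted with MeNH(OMe)·HCl and AlMe3 in CH2Cl2 into (2RS)-3-(3,4-dimethoxyphenyl)-N-methoxy-N,2-dimethyl-3-oxopropanamide F1. This keto amide would then be reduced by Noyori–Ikariya transfer hydrogenation under dynamic kinetic resolution (RuCl(p-cymene)[(R,R)-TsDPEN], HCO2H/Et3N, CH2Cl2, 30 °C), a reaction type known to give syn-3-hydroxy-2-alkyl amides. The fallback comes back to the route at 4.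

Step 9. The hydroxyl-bound chelate might not dominate, giving poor facial selectivity, or the C3=CH2 double bond might migrate before it is reduced. The fallback replaces substrate control by catalyst control on a different alkene. It sets out from 11, whose double bond would be moved into conjugation with ring B (RuHCl(CO)(PPh3)3, toluene, 80 °C) to give (1R,2S,3E)-4-(4-{[tert-butyl(dimethyl)silyl]oxy}-3-methoxyphenyl)-1-(3,4-dimethoxyphenyl)-2,3-dimethylbut-3-en-1-ol F2. This aryl-substituted trisubstituted alkene belongs to the best substrate class of chiral iridium phosphine–oxazoline catalysts and would be hydrogenated with [Ir(cod)(tBu-PHOX)]BArF (ligand enantiomer chosen for 3R; H2, 50 bar, CH2Cl2). The fallback comes back to the route at 12.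

Step 8. The titanium–aluminium reagent might cause retro-aldol cleavage or epimerisation next to the ketone of the free hydroxy ketone, or the hydroxyl might use up the reagent. The fallback is a two-stage Peterson olefination that sets out from 10. Addition of Me3SiCH2Li/CeCl3 (THF, −78 °C), a non-basic organocerium reagent, would give (2RS,3R,4R)-1-(4-{[tert-butyl(dimethyl)silyl]oxy}-3-methoxyphenyl)-4-(3,4-dimethoxyphenyl)-3-methyl-2-[(trimethylsilyl)methyl]butane-2,4-diol F3. Treatment with KH (THF, 0 °C) would then eliminate silanolate to form the C3=CH2 bond. The fallback comes back to the route at 11.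

Further compounds
F1 | step 2 | (2RS)-3-(3,4-dimethoxyphenyl)-N-methoxy-N,2-dimethyl-3-oxopropanamide | CON(C)C(=O)C(C)C(=O)c1ccc(OC)c(OC)c1
F2 | step 9 | (1R,2S,3E)-4-(4-{[tert-butyl(dimethyl)silyl]oxy}-3-methoxyphenyl)-1-(3,4-dimethoxyphenyl)-2,3-dimethylbut-3-en-1-ol | COc1cc(/C=C(\C)[C@H](C)[C@@H](O)c2ccc(OC)c(OC)c2)ccc1O[Si](C)(C)C(C)(C)C
F3 | step 8 | (2RS,3R,4R)-1-(4-{[tert-butyl(dimethyl)silyl]oxy}-3-methoxyphenyl)-4-(3,4-dimethoxyphenyl)-3-methyl-2-[(trimethylsilyl)methyl]butane-2,4-diol | COc1cc(CC(O)(C[Si](C)(C)C)[C@H](C)[C@@H](O)c2ccc(OC)c(OC)c2)ccc1O[Si](C)(C)C(C)(C)C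
A1 | direct plan | (4R)-4-{[3-methoxy-4-(prop-2-enyloxy)phenyl]methyl}oxolan-2-one | O=C1C[C@@H](Cc2ccc(OCC=C)c(OC)c2)CO1
A2 | direct plan | (3S,4R)-3-[(R)-(3,4-dimethoxyphenyl)(hydroxy)methyl]-4-{[3-methoxy-4-(prop-2-enyloxy)phenyl]methyl}oxolan-2-one | O=C1OC[C@H](Cc2ccc(OCC=C)c(OC)c2)[C@H]1[C@@H](O)c1ccc(OC)c(OC)c1
A3 | direct plan | (2R,3R)-2-[(R)-{[tert-butyl(dimethyl)silyl]oxy}(3,4-dimethoxyphenyl)methyl]-3-{[3-methoxy-4-(prop-2-enyloxy)phenyl]methyl}butane-1,4-diyl dimethanesulfonate | CS(=O)(=O)OC[C@H](Cc1ccc(OCC=C)c(OC)c1)[C@H](COS(C)(=O)=O)[C@@H](O[Si](C)(C)C(C)(C)C)c1ccc(OC)c(OC)c1
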